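(The numbers in the tables were generated by integration for an exercise; the scatter is artificial.)

Time is the first setting I would turn on this flask, so I count it in halvings of the electrophile, not in minutes.

common to all: electrophile 0.20 mM (fed, over 20 s)

| run | nucleophile | free base | remark | time |
|---|---|---|---|---|
| birch | 0.13 mM | 0.60 mM | run made earlier; the fed solution adds 1.0 times the starting volume |  |
| alder | 0.52 mM | 0.60 mM | run made earlier; the fed solution adds 1.0 times the starting volume |  |
| cedar | 0.26 mM | 1.2 mM | run made earlier; the fed solution adds 1.0 times the starting volume |  |
| flask | 0.260 mM | 0.600 mM | the fed solution adds 1.0 times the starting volume | 5.0 min |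

- birch (time / min: electrophile / %, target / %): 0.417: 85, 8; 0.667: 74, 8; 1.00: 61, 11; 1.33: 53, 5; 2.00: 36, 5; 3.00: 28, 2; 5.00: 16, 2
- alder (time / min: electrophile / %, target / %): 0.250: 52, 11; 0.833: 19, 25; 1.33: 4, 25; 2.00: 0, 28; 3.00: 0, 26; 4.00: 1, 25; 5.00: 1, 25
- cedar (time / min: electrophile / %, target / %): 0.417: 75, 11; 1.33: 26, 12; 2.50: 8, 14; 4.00: 3, 14; 5.00: 2, 10

(scatter of a reading: 2 percentage points)

- percent here means electrophile units held: one side product counts as two
- amounts are per litre of the starting volume; all of the dose is in the solution fed
- the earlier runs were read with a standard deviation of 2 percentage points
- what may be going on: acid set free + free base <-> salt of the base; electrophile + nucleophile -> acid set free + target; target <-> isomer of the product; nucleophile + acid set free <-> protonated nucleophile; electrophile + target -> side product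
- percentages count the whole charge, also what has not yet gone in
- the earlier runs do not show how much of nucleophile is bound; that part of a forecast is a guess

* part of the electrophile that has reacted at 5.0 min
* share of the unused nucleophile that is free and not bound as protonated nucleophile, at 5.0 min

Cedar has the flask's charge of nucleophile, so I read my number there. Between 1.33 min and 2.50 min cedar's electrophile falls from 26% to 8%, which gives 0.688 min, a pseudo-first-order reading with the scatter of those two points. This is the late half-life, the time in which c(electrophile) halves once the feed is over.

Time first: from 2.50 min to 5.0 min are 3.63 halvings, so by hand 0.645% of the charge remains. The feed next: it lasts 20 s, about half of one half-life, and it ends earlier than that reading, so it stays outside the count. The nucleophile next: read after the feed in the same way, the half-life is 0.221 min in alder, between 0.833 min and 1.33 min, and 2.56 min in birch, between 2.00 min and 5.00 min, so my count holds for this charge of nucleophile. Last the free base: the flask has 0.600 mM against 0.20 mM of electrophile, so I carry cedar's half-life across unchanged, although cedar had twice the free base; that step is a judgement. My reckoning therefore says 99.4% reacted. For the free share of nucleophile I have no reading and give no number.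

The forecast says 97% reacted (from 92% to 99.5%), lower than my figure; it too holds that the flask “should therefore follow cedar”. For the free share it guesses 85% (from 55% to 99%).

The flask gives 99.0% reacted and 72.8% of the unused nucleophile free; at 5.0 min it holds 0.0201 mM of protonated nucleophile, and 88% of its charged free base is left. My count promised 7.28 halvings of the charge by then. At 0.96% left the flask made 6.70, and the neighbour with 0.36 mM of free base made 6.27, with 1.3% of its electrophile left.

    acid set free + free base ⇌ salt of the base, settled at all times (K = 8.40 × 10⁶ /M)
    electrophile + nucleophile → acid set free + target (k = 120 /M/s)
    target ⇌ isomer of the product (K = 0.210, k = 0.0300 /s)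
    nucleophile + acid set free ⇌ protonated nucleophile, settled at all times (K = 2.30 × 10⁷ /M)
    electrophile + target → side product (k = 720 /M/s)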